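**Retrosynthetic overview**
- Feature: in the 2,3-dihydro-1,4-benzodioxine core (O1, C2 with the syringyl ring, C3 with CH2OH, O4; benzo ring = ring A) C3 is bonded to three different partners: O4 of ring A, the CH2OH carbon and benzylic C2. C3 is therefore treated as a carbene carbon.
- Key disconnection: O4–C3 and C3–C2 are made together from a ring A phenol, ethyl diazoacetate and O-acetylsyringaldehyde (rhodium carbene, oxonium ylide, aldol capture under a chiral phosphoric acid). This step fixes C3.
- O1–C2 disconnection: acid-mediated closure through the p-hydroxybenzyl cation. This is the only ring formed in the route (the dioxine ring; both arenes are bought), and it sets C2 trans to C3.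
- Side chain: ring A carries the three-carbon chain as an ethyl (E)-propenoate from the start, so both ethyl esters are reduced together in the last step.

Key step: step 4

**Assumptions**
- Target locants are used throughout: O1–C2(aryl)–C3(CH2OH)–O4, OMe on C5, side chain on C7. The target SMILES encodes the 2,3-trans (2S,3S) isomer.
- The sense of induction of the phosphoric acid at the carbene carbon cannot be predicted with confidence. Which enantiomer of TRIP is needed would be established on a first run.
- 3,4-Dihydroxy-5-methoxybenzaldehyde (5-hydroxyvanillin) is taken as commercially available.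

**Route**

Step 1
Reactants: 1 3,4-dihydroxy-5-methoxybenzaldehyde (5-hydroxyvanillin)
Product: 2 4-hydroxy-3-methoxy-5-(methoxymethoxy)benzaldehyde
Conditions: NaH (2.2 equiv), DMF, 0 °C; MOMCl (1.0 equiv), 0 °C → rt; aq. NH4Cl
Reagents that add atoms: chloromethyl methyl ether, COCCl
Why: Williamson-type O-alkylation of the catechol dianion, in which the 4-phenoxide is delocalised into the para-formyl group and flanked by two ortho substituents, so the localised, more basic meta-phenoxide should take the single equivalent of MOMCl.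

Step 2
Reactants: 2 4-hydroxy-3-methoxy-5-(methoxymethoxy)benzaldehyde
Product: 3 ethyl (E)-3-[4-hydroxy-3-methoxy-5-(methoxymethoxy)phenyl]prop-2-enoate
Conditions: Ph3P=CHCO2Et (1.3 equiv), toluene, 90 °C
Reagents that add atoms: ethyl (triphenylphosphoranylidene)acetate, CCOC(=O)C=P(c1ccccc1)(c1ccccc1)c1ccccc1
Why: Wittig olefination with a stabilised ylide, which tolerates the free phenol and the MOM acetal and should give the (E)-propenoate as stabilised ylides do.

Step 3
Reactants: 4 syringaldehyde (4-hydroxy-3,5-dimethoxybenzaldehyde)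
Product: 5 4-formyl-2,6-dimethoxyphenyl acetate
Conditions: Ac2O, pyridine, DMAP (cat.), CH2Cl2, rt
Reagents that add atoms: acetic anhydride, CC(=O)OC(C)=O
Why: DMAP-catalysed acylation of the hindered phenol, which caps the only O–H of the aldehyde partner and, as an electron-withdrawing group, raises the electrophilicity of the formyl group for step 4.

Step 4
Reactants: 3 ethyl (E)-3-[4-hydroxy-3-methoxy-5-(methoxymethoxy)phenyl]prop-2-enoate; 5 4-formyl-2,6-dimethoxyphenyl acetate (1.5 equiv); 6 ethyl diazoacetate (1.3 equiv)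
Product: 8 ethyl (2R,3S)-3-(4-acetoxy-3,5-dimethoxyphenyl)-2-{4-[(E)-3-ethoxy-3-oxoprop-1-en-1-yl]-2-methoxy-6-(methoxymethoxy)phenoxy}-3-hydroxypropanoate, via oxonium ylide 7 (not isolated)
Conditions: Rh2(OAc)4 (2 mol %), TRIP [3,3'-bis(2,4,6-triisopropylphenyl)-1,1'-binaphthyl-2,2'-diyl hydrogen phosphate, 10 mol %] as the enantiomer that leads to (2R,3S)-8, 4 Å molecular sieves, CH2Cl2, −10 °C; 6 added in CH2Cl2 by syringe pump over 4 h
Reagents that add atoms: none
Why: Proposed new method: Rh2(OAc)4 converts 6 into the rhodium carbene, the 4-OH of 3 (the only free O–H in the flask) adds to it to give oxonium ylide 7, in effect a rhodium-associated enol, and the chiral phosphoric acid, hydrogen-bonded to this enol and to the formyl oxygen of 5, delivers the enol carbon to the aldehyde before the 1,2-proton shift can finish a plain O–H insertion, so that O4–C3 and C3–C2 (target locants) form in one operation. The closest known reaction type is the Rh2(OAc)4/chiral phosphoric acid co-catalysed three-component coupling of aryldiazoacetates, alcohols and aldehydes or imines through trapped oxonium ylides; new here are the acceptor-only diazoacetate, a phenol as the O–H partner and an electron-rich aryl aldehyde. No ring is closed in this step. The stereocentre at C2 of the propanoate (C3 of the target) is set by the chiral phosphate, which fixes the face of the enol that meets the aldehyde in the doubly hydrogen-bonded transition state; the carbinol centre should come out syn from the same assembly but is not relied on, since step 5 resets it. The step needs aldol capture to outrun the proton shift and carbene dimerisation, which slow addition of 6 at low temperature, an excess of 5 and the electron-withdrawing acetate on 5 are meant to secure, and the flanking OMe and OMOM oxygens of 3 can hold the transferring proton and so lengthen the life of the ylide. Chemoselectivity rests on the substrates: the phenol oxygen of 5 is capped, and the conjugated, ester-bearing C=C of 3 is a poor partner for the electrophilic carbene.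

Step 5
Reactants: 8 ethyl (2R,3S)-3-(4-acetoxy-3,5-dimethoxyphenyl)-2-{4-[(E)-3-ethoxy-3-oxoprop-1-en-1-yl]-2-methoxy-6-(methoxymethoxy)phenoxy}-3-hydroxypropanoate
Product: 11 ethyl (2S,3R)-7-[(E)-3-ethoxy-3-oxoprop-1-en-1-yl]-2-(4-hydroxy-3,5-dimethoxyphenyl)-5-methoxy-2,3-dihydro-1,4-benzodioxine-3-carboxylate (target locants; 2,3-trans), via diphenol hydroxy ester 9 (not isolated), via quinone methide 10 (not isolated)
Conditions: HCl (1.25 M in EtOH), EtOH, rt → 50 °C
Reagents that add atoms: none
Why: Acid-catalysed ethanolysis strips the MOM acetal and the aryl acetate (the ethyl esters only exchange degenerately with the solvent), the freed 4-hydroxy-3,5-dimethoxybenzyl alcohol 9 ionises to the p-hydroxybenzyl cation/quinone methide 10, and the adjacent ring A phenol adds to its exocyclic carbon in a reversible 6-exo-trig closure of O1–C2, so the 2,3-trans (diequatorial) arrangement and thus 2S should result whatever the carbinol configuration of 8, while C3, which does not ionise, keeps its configuration.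

Step 6
Reactants: 11 ethyl (2S,3R)-7-[(E)-3-ethoxy-3-oxoprop-1-en-1-yl]-2-(4-hydroxy-3,5-dimethoxyphenyl)-5-methoxy-2,3-dihydro-1,4-benzodioxine-3-carboxylate
Product: 12 4-[(2S,3S)-3-(hydroxymethyl)-7-[(E)-3-hydroxyprop-1-en-1-yl]-5-methoxy-2,3-dihydro-1,4-benzodioxin-2-yl]-2,6-dimethoxyphenol (target)
Conditions: diisobutylaluminium hydride (8 equiv), CH2Cl2/THF, −78 → 0 °C; aq. potassium sodium tartrate
Reagents that add atoms: none
Why: Hydride reduction with excess diisobutylaluminium hydride, in which the phenol consumes one equivalent and both ethyl esters are then taken to primary alcohols, the cinnamate by 1,2-addition so that the E-olefin survives, and no stereocentre is touched (the descriptor at C3 changes from R to S only because CH2OH ranks below C2).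

**Compound list**
1 | 3,4-dihydroxy-5-methoxybenzaldehyde (5-hydroxyvanillin) | COc1cc(C=O)cc(O)c1O | starting material
2 | 4-hydroxy-3-methoxy-5-(methoxymethoxy)benzaldehyde | COCOc1cc(C=O)cc(OC)c1O | intermediate
3 | ethyl (E)-3-[4-hydroxy-3-methoxy-5-(methoxymethoxy)phenyl]prop-2-enoate | CCOC(=O)/C=C/c1cc(OC)c(O)c(OCOC)c1 | intermediate
4 | syringaldehyde (4-hydroxy-3,5-dimethoxybenzaldehyde) | COc1cc(C=O)cc(OC)c1O | starting material
5 | 4-formyl-2,6-dimethoxyphenyl acetate | CC(=O)Oc1c(OC)cc(C=O)cc1OC | intermediate
6 | ethyl diazoacetate | CCOC(=O)C=[N+]=[N-] | starting material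
7 | oxonium ylide from 3 and the carbene of 6 (drawn as the free ylide; rhodium-associated in the flask) | CCOC(=O)[CH-][OH+]c1c(OC)cc(/C=C/C(=O)OCC)cc1OCOC | intermediate
8 | ethyl (2R,3S)-3-(4-acetoxy-3,5-dimethoxyphenyl)-2-{4-[(E)-3-ethoxy-3-oxoprop-1-en-1-yl]-2-methoxy-6-(methoxymethoxy)phenoxy}-3-hydroxypropanoate | CC(=O)Oc1c(OC)cc(cc1OC)[C@H](O)[C@H](C(=O)OCC)Oc1c(OCOC)cc(/C=C/C(=O)OCC)cc1OC | intermediate
9 | ethyl (2R,3S)-2-{4-[(E)-3-ethoxy-3-oxoprop-1-en-1-yl]-2-hydroxy-6-methoxyphenoxy}-3-hydroxy-3-(4-hydroxy-3,5-dimethoxyphenyl)propanoate | COc1cc(cc(OC)c1O)[C@H](O)[C@H](C(=O)OCC)Oc1c(O)cc(/C=C/C(=O)OCC)cc1OC | intermediate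
10 | ethyl (2R)-3-(3,5-dimethoxy-4-oxocyclohexa-2,5-dien-1-ylidene)-2-{4-[(E)-3-ethoxy-3-oxoprop-1-en-1-yl]-2-hydroxy-6-methoxyphenoxy}propanoate (quinone methide; its O-protonated form is the p-hydroxybenzyl cation) | O=C1C(OC)=CC(=C[C@H](C(=O)OCC)Oc2c(O)cc(/C=C/C(=O)OCC)cc2OC)C=C1OC | intermediate
11 | ethyl (2S,3R)-7-[(E)-3-ethoxy-3-oxoprop-1-en-1-yl]-2-(4-hydroxy-3,5-dimethoxyphenyl)-5-methoxy-2,3-dihydro-1,4-benzodioxine-3-carboxylate (target locants; trans) | COc1cc([C@@H]2Oc3cc(/C=C/C(=O)OCC)cc(OC)c3O[C@H]2C(=O)OCC)cc(OC)c1O | intermediate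
12 | 4-[(2S,3S)-3-(hydroxymethyl)-7-[(E)-3-hydroxyprop-1-en-1-yl]-5-methoxy-2,3-dihydro-1,4-benzodioxin-2-yl]-2,6-dimethoxyphenol | COc1cc([C@@H]2Oc3cc(/C=C/CO)cc(OC)c3O[C@H]2CO)cc(OC)c1O | target

**Totals**
Total step count: 6. Longest linear sequence: 5 steps (steps 1, 2, 4, 5, 6).

**Steps most likely to fail**

Step 4. The proton shift may outrun aldol capture, so that only O–H insertion to the aryloxyacetate occurs. The phosphate may also fail to control the face at the carbene carbon, or the carbene may be lost to dimerisation or to carbonyl-ylide formation with the excess aldehyde. The fallback is an auxiliary-controlled glycolate aldol of known type; it sets out from 3 and 5 and comes back to the route at 11. (R)-4-Benzyloxazolidin-2-one would be N-acylated (n-BuLi, bromoacetyl bromide, THF, −78 °C) to (R)-4-benzyl-3-(bromoacetyl)oxazolidin-2-one F1. Phenol 3 would be O-alkylated with it (K2CO3, acetone, rt) to the aryloxyacetyl imide F2. Its Z-boron enolate (Bu2BOTf, iPr2NEt, CH2Cl2, −78 °C, non-oxidative work-up) should add to 5 through a Zimmerman–Traxler chair to give the Evans syn aldol imide F3, with 2R fixed by the (R)-auxiliary. Ethanolic HCl as in step 5 should then close the dioxine ring to the benzodioxane imide F4. EtMgBr in EtOH (bromomagnesium ethoxide, 0 °C) would exchange the auxiliary for OEt and give 11.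

Step 5. The benzylic cation may lose the proton at the ester-bearing carbon (E1) to give an aryloxy-cinnamate, which erases C3. Ethanolysis of the hindered acetate may also be too slow for the cation to form. The fallback changes the order of events so that the classical closure of a 1-aryl-2-aryloxypropane-1,3-diol is used; it sets out from 8 and comes back at 12. NaBH4 in THF/EtOH at 0 °C should reduce the activated α-aryloxy-β-hydroxy ester and cleave the aryl acetate while leaving the conjugated ethyl ester, giving the diol ethyl (E)-3-{4-[(1S,2S)-1,3-dihydroxy-1-(4-hydroxy-3,5-dimethoxyphenyl)propan-2-yl]oxy-3-methoxy-5-(methoxymethoxy)phenyl}prop-2-enoate F5. Ethanolic HCl at rt would then remove the MOM group and close O1–C2 through the same cation, now without an acidified proton next to it, to the trans hydroxymethyl cinnamate F6. Diisobutylaluminium hydride would reduce the remaining ester to give 12.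

Step 1. The single equivalent of MOMCl may alkylate the wrong phenoxide or both. The fallback uses the opposite selectivity of weak-base alkylation and a temporary group; it sets out from 1 and comes back at 2. Allyl bromide with NaHCO3 and NaI in DMF at 40 °C should alkylate only the acidic para-formyl phenol, giving 4-(allyloxy)-3-hydroxy-5-methoxybenzaldehyde F7. MOMCl and iPr2NEt in CH2Cl2 would protect the remaining meta hydroxyl, giving 4-(allyloxy)-3-methoxy-5-(methoxymethoxy)benzaldehyde F8. Pd(PPh3)4 (zerovalent palladium) with morpholine in THF would remove the allyl group and give 2.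

**Further compounds**
F1 | step 4 | (R)-4-benzyl-3-(bromoacetyl)oxazolidin-2-one | O=C(CBr)N1[C@H](Cc2ccccc2)COC1=O
F2 | step 4 | ethyl (E)-3-[4-{2-[(R)-4-benzyl-2-oxooxazolidin-3-yl]-2-oxoethoxy}-3-methoxy-5-(methoxymethoxy)phenyl]prop-2-enoate | CCOC(=O)/C=C/c1cc(OC)c(OCC(=O)N2[C@H](Cc3ccccc3)COC2=O)c(OCOC)c1
F3 | step 4 | (R)-4-benzyl-3-[(2R,3S)-3-(4-acetoxy-3,5-dimethoxyphenyl)-2-{4-[(E)-3-ethoxy-3-oxoprop-1-en-1-yl]-2-methoxy-6-(methoxymethoxy)phenoxy}-3-hydroxypropanoyl]oxazolidin-2-one | CC(=O)Oc1c(OC)cc(cc1OC)[C@H](O)[C@H](C(=O)N1[C@H](Cc2ccccc2)COC1=O)Oc1c(OCOC)cc(/C=C/C(=O)OCC)cc1OC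
F4 | step 4 | ethyl (E)-3-[(2S,3R)-3-{[(R)-4-benzyl-2-oxooxazolidin-3-yl]carbonyl}-2-(4-hydroxy-3,5-dimethoxyphenyl)-5-methoxy-2,3-dihydro-1,4-benzodioxin-7-yl]prop-2-enoate | COc1cc([C@@H]2Oc3cc(/C=C/C(=O)OCC)cc(OC)c3O[C@H]2C(=O)N2[C@H](Cc3ccccc3)COC2=O)cc(OC)c1O
F5 | step 5 | ethyl (E)-3-{4-[(1S,2S)-1,3-dihydroxy-1-(4-hydroxy-3,5-dimethoxyphenyl)propan-2-yl]oxy-3-methoxy-5-(methoxymethoxy)phenyl}prop-2-enoate | COc1cc(cc(OC)c1O)[C@H](O)[C@H](CO)Oc1c(OCOC)cc(/C=C/C(=O)OCC)cc1OC
F6 | step 5 | ethyl (E)-3-[(2S,3S)-2-(4-hydroxy-3,5-dimethoxyphenyl)-3-(hydroxymethyl)-5-methoxy-2,3-dihydro-1,4-benzodioxin-7-yl]prop-2-enoate | COc1cc([C@@H]2Oc3cc(/C=C/C(=O)OCC)cc(OC)c3O[C@H]2CO)cc(OC)c1O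
F7 | step 1 | 4-(allyloxy)-3-hydroxy-5-methoxybenzaldehyde | C=CCOc1c(O)cc(C=O)cc1OC
F8 | step 1 | 4-(allyloxy)-3-methoxy-5-(methoxymethoxy)benzaldehyde | C=CCOc1c(OCOC)cc(C=O)cc1OC
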